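**Retrosynthetic overview**
- The target comes from its 9-O-MOM ether by acid hydrolysis; the C3 ester bond is made by Yamaguchi coupling of the core 3α-alcohol with (2Z)-4-angeloyloxy-3-methylbut-2-enoic acid (from a silyl propargyl ether: Boc2O acylation, Me2CuLi syn-addition, angeloylation, tert-butyl ester cleavage).
- The 7-isopropylidene group comes from an aldol addition of the C7 enolate to acetone and dehydration; the diosphenol comes from the 9(10)-en-8-one by nucleophilic epoxidation and acid isomerisation.
- The 3α-OH and 4β-CH3 come from α-face hydroboration of a C3=C4(CH3) alkene, made from the C4 ketone (enol triflate, Me2CuLi) while the enone is masked as a dithiolane.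
- The decalin is (S)-Wieland–Miescher ketone: the key C–C bond is the intermolecular Michael addition of 2-methylcyclohexane-1,3-dione to methyl vinyl ketone.
- Ring order: ring A is carried in with the dione; ring B is closed second by the L-proline aldol condensation, which sets C5.

Assumption and convention (one line): the target is the 9-hydroxy-9(10)-en-8-one tautomer drawn in the SMILES; the decalin is numbered as in eremophilane (C3 = O-bearing carbon, C4/C5 = methyl-bearing carbons, C8 = ring C=O, ring A = C1–C5/C10, ring B = C5–C10), β is the face of the C5 methyl, and the C5 label changes from S (in 5) to R (target) only through CIP priorities.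

Step 1
Reactants: 1 2-methylcyclohexane-1,3-dione; 2 methyl vinyl ketone
Product: 3 2-methyl-2-(3-oxobutyl)cyclohexane-1,3-dione
Conditions: H2O, AcOH (cat.), hydroquinone (cat.), 75 °C
Reagents that add atoms: none
Why: Intermolecular Michael addition of the 1,3-dione enol to the enone joins the two fragments (future C5–C6 bond) and creates the quaternary carbon; the product is still achiral.

Step 2
Reactants: 3
Product: 5 (S)-Wieland–Miescher ketone, via cis-fused ketol 4 (not isolated)
Conditions: L-proline (5 mol %), DMSO, rt, 5 d; recrystallisation (Et2O/hexane) to >99% ee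
Reagents that add atoms: none
Why: Hajos–Parrish–Eder–Sauer–Wiechert reaction: the proline enamine of the side-chain ketone attacks one of the two enantiotopic ring carbonyls (intramolecular aldol, then dehydration), closing ring B and setting C5 as S, the known outcome with L-proline.

Step 3
Reactants: 5
Product: 6 enone dithiolane of 5 with free C4 ketone
Conditions: HSCH2CH2SH (1.05 equiv), p-TsOH·H2O (cat.), AcOH, rt
Reagents that add atoms: ethane-1,2-dithiol, SCCS
Why: Acid-catalysed thioketalisation is selective for the unhindered enone carbonyl (the C4 ketone is neopentylic) and leaves the double bond at C9=C10.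

Step 4
Reactants: 6
Product: 8 C4 enol triflate of 6, via potassium enolate 7 (not isolated)
Conditions: KN(SiMe3)2, THF, −78 °C; then PhNTf2, −78 → 0 °C
Reagents that add atoms: N-phenylbis(trifluoromethanesulfonimide), O=S(=O)(N(c1ccccc1)S(=O)(=O)C(F)(F)F)C(F)(F)F
Why: Enolate O-sulfonylation; the ketone can enolise only towards C3 because C5 is quaternary, so a single enol triflate forms.

Step 5
Reactants: 8
Product: 9 4,5β-dimethyl-3,9(10)-diene dithiolane
Conditions: Me2CuLi (from CuI, copper monoiodide, + 2 MeLi), THF, −15 → 0 °C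
Reagents that add atoms: lithium dimethylcuprate, [Li+].C[Cu-]C
Why: Cuprate–enol triflate cross-coupling replaces OTf by CH3 without moving the C3=C4 double bond and tolerates the dithiolane.

Step 6
Reactants: 9
Product: 11 3α-hydroxy-4β,5β-dimethyl-9(10)-ene dithiolane, via C3 alkylborane 10 (not isolated)
Conditions: BH3·THF (1.1 equiv), THF, 0 °C → rt; then 3 M NaOH, 30% H2O2, 0 °C (brief)
Reagents that add atoms: hydrogen peroxide, OO
Why: Hydroboration–oxidation adds H and B syn and anti-Markovnikov from the α face (opposite the pseudoaxial C5 methyl), setting 3α-OH and 4β-CH3 (cis to the C5 methyl) together, while the C9=C10 alkene, flanked by the spiro-dithiolane and the quaternary C5, should react more slowly.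

Step 7
Reactants: 11
Product: 12 3α-hydroxy-4β,5β-dimethyl-9(10)-en-8-one
Conditions: MeI, CaCO3, MeCN/H2O (4:1), 60 °C
Reagents that add atoms: water, O
Why: S-Alkylative hydrolysis of the allylic dithiolane regenerates the conjugated enone under near-neutral conditions that leave the free secondary alcohol untouched.

Step 8
Reactants: 12
Product: 13 9β,10β-epoxy-3α-hydroxy-4β,5β-dimethyldecalin-8-one
Conditions: 30% H2O2, NaOH, MeOH, 0 °C → rt
Reagents that add atoms: hydrogen peroxide, OO
Why: Weitz–Scheffer nucleophilic epoxidation of the enone gives mainly the β-epoxide, and the epoxide configuration does not matter because both epimers converge in step 9.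

Step 9
Reactants: 13
Product: 14 3α,9-dihydroxy-4β,5β-dimethyl-9(10)-en-8-one (diosphenol)
Conditions: 10% aq. H2SO4, THF, 60 °C
Reagents that add atoms: none
Why: Acid-catalysed epoxy ketone to diosphenol isomerisation (opening at tertiary C10, then loss of water) gives the 8,9-dione, which rests as the more substituted conjugated 9-hydroxy-9(10)-en-8-one enol, as in the analogous steroid 4-hydroxy-4-en-3-ones.

Step 10
Reactants: 14
Product: 15 9-O-methoxymethyl diosphenol with free 3α-OH
Conditions: MOMCl (1.1 equiv), i-Pr2NEt, CH2Cl2, 0 °C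
Reagents that add atoms: chloromethyl methyl ether, COCCl
Why: Williamson-type O-alkylation of the acidic enol OH with a hard electrophile is much faster than reaction of the hindered neutral C3 alcohol.

Step 11
Reactants: 15
Product: 16 3α-O-TBS 9-O-MOM enone
Conditions: TBSCl, imidazole, DMAP (cat.), DMF, 40 °C
Reagents that add atoms: tert-butyldimethylsilyl chloride, CC(C)(C)[Si](C)(C)Cl
Why: Silyl ether formation protects the remaining secondary alcohol under conditions that do not harm the MOM enol ether.

Step 12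
Reactants: 16
Product: 18 C7 acetone aldol adduct, via lithium enolate 17 (not isolated)
Conditions: LiN(i-Pr)2, THF, −78 °C; acetone, −78 °C; AcOH/THF quench at −78 °C
Reagents that add atoms: acetone, CC(C)=O
Why: Kinetic deprotonation at C7 (the only α-CH2, since C9 is fully substituted) and intermolecular aldol addition to acetone from the α face; the C7 configuration is erased in step 13.

Step 13
Reactants: 18
Product: 20 3α-O-TBS 9-O-MOM 7-isopropylidene dienone, via tertiary mesylate 19 (not isolated)
Conditions: MsCl, Et3N, CH2Cl2, 0 °C; then DBU, rt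
Reagents that add atoms: none
Why: Mesylation of the tertiary alcohol and E1cB elimination through the C7 enolate gives the conjugated tetrasubstituted isopropylidene rather than the isopropenyl isomer.

Step 14
Reactants: 20
Product: 21 3α-hydroxy 9-O-MOM 7-isopropylidene dienone
Conditions: HF·pyridine, pyridine, THF, 0 °C → rt
Reagents that add atoms: none
Why: Fluoride-mediated desilylation frees the C3 alcohol, while the MOM enol ether (comparable to an aryl MOM ether) and the dienone are stable to buffered HF.

Step 15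
Reactants: 22 tert-butyldimethyl(prop-2-yn-1-yloxy)silane
Product: 24 tert-butyl 4-(tert-butyldimethylsilyloxy)but-2-ynoate, via lithium acetylide 23 (not isolated)
Conditions: n-BuLi, THF, −78 °C; then Boc2O, −78 → 0 °C
Reagents that add atoms: di-tert-butyl dicarbonate, CC(C)(C)OC(=O)OC(=O)OC(C)(C)C
Why: C-Acylation of the lithium acetylide with Boc2O gives the tert-butyl ynoate directly.

Step 16
Reactants: 24
Product: 26 tert-butyl (2Z)-4-(tert-butyldimethylsilyloxy)-3-methylbut-2-enoate, via alkenylcuprate 25 (not isolated)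
Conditions: Me2CuLi (from CuI, copper monoiodide, + 2 MeLi), THF, −78 °C; then MeOH, −78 °C
Reagents that add atoms: lithium dimethylcuprate, [Li+].C[Cu-]C
Why: syn-Carbocupration (conjugate addition) of the ynoate and cold protonation with retention place CH3 cis to H, so CH2O ends up cis to the ester (Z); a silyl ether is not a leaving group, so no allene forms.

Step 17
Reactants: 26
Product: 27 tert-butyl (2Z)-4-hydroxy-3-methylbut-2-enoate
Conditions: HF·pyridine, pyridine, THF, 0 °C; crude product used at once
Reagents that add atoms: none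
Why: Buffered fluoride desilylation; the bulky tert-butyl ester slows lactonisation of the Z hydroxy ester to the butenolide, and the material is kept cold and used directly for that reason.

Step 18
Reactants: 27; 28 angelic acid
Product: 30 tert-butyl (2Z)-3-methyl-4-[(2Z)-2-methylbut-2-enoyloxy]but-2-enoate, via angelic mixed anhydride 29 (not isolated)
Conditions: 28, 2,4,6-Cl3C6H2COCl, Et3N, toluene, rt; then 27, 60 °C (no DMAP)
Reagents that add atoms: none
Why: Yamaguchi-type esterification through the mixed anhydride without a nucleophilic catalyst acylates the primary allylic alcohol without angelate-to-tiglate isomerisation and keeps both Z alkenes.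

Step 19
Reactants: 30
Product: 31 (2Z)-3-methyl-4-[(2Z)-2-methylbut-2-enoyloxy]but-2-enoic acid
Conditions: TFA/CH2Cl2 (1:4), 0 °C → rt
Reagents that add atoms: none
Why: Acidolysis of the tert-butyl ester (loss of isobutene) leaves the allylic angelate and both Z alkenes intact, and the O-acyl group prevents lactonisation of the free acid.

Step 20
Reactants: 21; 31
Product: 33 9-O-methoxymethyl ether of the target, via mixed anhydride 32 (not isolated)
Conditions: 31, 2,4,6-Cl3C6H2COCl, Et3N, toluene, rt; then 21, DMAP, rt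
Reagents that add atoms: none
Why: Yamaguchi esterification acylates the hindered equatorial C3 alcohol at oxygen (retention at C3), while the diosphenol OH is masked so only one hydroxyl can react.

Step 21
Reactants: 33
Product: 34 target CNP0228871.1
Conditions: TFA/CH2Cl2/H2O (10:89:1), 0 °C
Reagents that add atoms: none
Why: Acid hydrolysis of the enol MOM acetal releases the diosphenol under conditions too mild to cleave or isomerise the two unsaturated esters.

**Compound list**
1 | 2-methylcyclohexane-1,3-dione | CC1C(=O)CCCC1=O | starting material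
2 | methyl vinyl ketone (but-3-en-2-one) | CC(=O)C=C | starting material
3 | 2-methyl-2-(3-oxobutyl)cyclohexane-1,3-dione | CC(=O)CCC1(C)C(=O)CCCC1=O | intermediate
4 | (4aS,8aS)-4a-hydroxy-8a-methyloctahydronaphthalene-1,6-dione, cis-fused ketol (not isolated) | C[C@]12CCC(=O)C[C@@]1(O)CCCC2=O | intermediate
5 | (S)-Wieland–Miescher ketone, (8aS)-8a-methyl-3,4,8,8a-tetrahydronaphthalene-1,6(2H,7H)-dione | C[C@]12CCC(=O)C=C1CCCC2=O | intermediate
6 | 5 with the enone carbonyl (C8) as spiro-1,3-dithiolane; C4 ketone free, 9(10)-ene, 5β-methyl | C[C@]12CCC3(SCCS3)C=C1CCCC2=O | intermediate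
7 | potassium C3(4)-enolate of 6 (not isolated) | [K+].C[C@]12CCC3(SCCS3)C=C1CCC=C2[O-] | intermediate
8 | C4 enol triflate of 6 (3,9(10)-dien-4-yl trifluoromethanesulfonate, C8 dithiolane) | C[C@]12CCC3(SCCS3)C=C1CCC=C2OS(=O)(=O)C(F)(F)F | intermediate
9 | 4,5β-dimethyl-3,9(10)-diene, C8 dithiolane | C[C@]12CCC3(SCCS3)C=C1CCC=C2C | intermediate
10 | 3α-boryl-4β,5β-dimethyl-9(10)-ene, C8 dithiolane (alkylborane, not isolated) | B[C@@H]1CCC2=CC3(SCCS3)CC[C@]2(C)[C@H]1C | intermediate
11 | 3α-hydroxy-4β,5β-dimethyl-9(10)-ene, C8 dithiolane | O[C@@H]1CCC2=CC3(SCCS3)CC[C@]2(C)[C@H]1C | intermediate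
12 | (4aR,5R,6R)-6-hydroxy-4a,5-dimethyl-4,4a,5,6,7,8-hexahydronaphthalen-2(3H)-one (3α-hydroxy-4β,5β-dimethyl-9(10)-en-8-one) | O[C@@H]1CCC2=CC(=O)CC[C@]2(C)[C@H]1C | intermediate
13 | 9β,10β-epoxy-3α-hydroxy-4β,5β-dimethyldecalin-8-one (major epoxide epimer) | O[C@@H]1CC[C@]23O[C@H]2C(=O)CC[C@]3(C)[C@H]1C | intermediate
14 | 3α,9-dihydroxy-4β,5β-dimethyl-9(10)-en-8-one (diosphenol) | O[C@@H]1CCC2=C(O)C(=O)CC[C@]2(C)[C@H]1C | intermediate
15 | 3α-hydroxy-9-(methoxymethoxy)-4β,5β-dimethyl-9(10)-en-8-one | O[C@@H]1CCC2=C(OCOC)C(=O)CC[C@]2(C)[C@H]1C | intermediate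
16 | 3α-(tert-butyldimethylsilyloxy)-9-(methoxymethoxy)-4β,5β-dimethyl-9(10)-en-8-one | CC(C)(C)[Si](C)(C)O[C@@H]1CCC2=C(OCOC)C(=O)CC[C@]2(C)[C@H]1C | intermediate
17 | lithium C7(8)-enolate of 16 (not isolated) | [Li+].CC(C)(C)[Si](C)(C)O[C@@H]1CCC2=C(OCOC)C([O-])=CC[C@]2(C)[C@H]1C | intermediate
18 | 7α-(2-hydroxypropan-2-yl) derivative of 16 (aldol adduct; C7 epimer inconsequential) | CC(C)(C)[Si](C)(C)O[C@@H]1CCC2=C(OCOC)C(=O)[C@H](C(C)(C)O)C[C@]2(C)[C@H]1C | intermediate
19 | tertiary methanesulfonate of 18 (not isolated) | CC(C)(C)[Si](C)(C)O[C@@H]1CCC2=C(OCOC)C(=O)[C@H](C(C)(C)OS(C)(=O)=O)C[C@]2(C)[C@H]1C | intermediate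
20 | 3α-(tert-butyldimethylsilyloxy)-9-(methoxymethoxy)-4β,5β-dimethyl-7-(propan-2-ylidene)-9(10)-en-8-one | CC(C)(C)[Si](C)(C)O[C@@H]1CCC2=C(OCOC)C(=O)C(=C(C)C)C[C@]2(C)[C@H]1C | intermediate
21 | 3α-hydroxy-9-(methoxymethoxy)-4β,5β-dimethyl-7-(propan-2-ylidene)-9(10)-en-8-one | O[C@@H]1CCC2=C(OCOC)C(=O)C(=C(C)C)C[C@]2(C)[C@H]1C | intermediate
22 | tert-butyldimethyl(prop-2-yn-1-yloxy)silane | C#CCO[Si](C)(C)C(C)(C)C | starting material
23 | lithium acetylide of 22 (not isolated) | [Li]C#CCO[Si](C)(C)C(C)(C)C | intermediate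
24 | tert-butyl 4-(tert-butyldimethylsilyloxy)but-2-ynoate | CC(C)(C)OC(=O)C#CCO[Si](C)(C)C(C)(C)C | intermediate
25 | lithium alkenyl(methyl)cuprate from syn addition to 24, Cu cis to the new CH3 (not isolated) | [Li+].CC(C)(C)OC(=O)/C([Cu-]C)=C(C)\CO[Si](C)(C)C(C)(C)C | intermediate
26 | tert-butyl (2Z)-4-(tert-butyldimethylsilyloxy)-3-methylbut-2-enoate | CC(C)(C)OC(=O)/C=C(C)\CO[Si](C)(C)C(C)(C)C | intermediate
27 | tert-butyl (2Z)-4-hydroxy-3-methylbut-2-enoate | CC(C)(C)OC(=O)/C=C(C)\CO | intermediate
28 | angelic acid, (2Z)-2-methylbut-2-enoic acid | C/C=C(/C)C(=O)O | starting material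
29 | (2Z)-2-methylbut-2-enoic 2,4,6-trichlorobenzoic anhydride (not isolated) | C/C=C(/C)C(=O)OC(=O)c1c(Cl)cc(Cl)cc1Cl | intermediate
30 | tert-butyl (2Z)-3-methyl-4-{[(2Z)-2-methylbut-2-enoyl]oxy}but-2-enoate | C/C=C(/C)C(=O)OC/C(C)=C\C(=O)OC(C)(C)C | intermediate
31 | (2Z)-3-methyl-4-{[(2Z)-2-methylbut-2-enoyl]oxy}but-2-enoic acid | C/C=C(/C)C(=O)OC/C(C)=C\C(=O)O | intermediate
32 | mixed anhydride of 31 with 2,4,6-trichlorobenzoic acid (not isolated) | C/C=C(/C)C(=O)OC/C(C)=C\C(=O)OC(=O)c1c(Cl)cc(Cl)cc1Cl | intermediate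
33 | 9-O-methoxymethyl ether of the target | C/C=C(/C)C(=O)OC/C(C)=C\C(=O)O[C@@H]1CCC2=C(OCOC)C(=O)C(=C(C)C)C[C@]2(C)[C@H]1C | intermediate
34 | (1R,2R,8aR)-5-hydroxy-1,8a-dimethyl-6-oxo-7-(propan-2-ylidene)-1,2,3,4,6,7,8,8a-octahydronaphthalen-2-yl (2Z)-3-methyl-4-{[(2Z)-2-methylbut-2-enoyl]oxy}but-2-enoate (CNP0228871.1) | C/C=C(/C)C(=O)OC/C(C)=C\C(=O)O[C@@H]1CCC2=C(O)C(=O)C(=C(C)C)C[C@]2(C)[C@H]1C | target

**Totals**
Total steps: 21. Longest linear sequence: 16 (steps 1–14, then 20 and 21); the side chain takes steps 15–19.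

**Three steps most likely to fail, each with one fallback**

Step 6, chemoselective hydroboration of the ring A alkene beside the C9=C10 alkene and the dithiolane. The fallback sets out from 9 and removes borane from the plan. The dithiolane is hydrolysed first (MeI, CaCO3, aqueous MeCN) to the 4,5β-dimethyl-3,9(10)-dien-8-one F1. mCPBA/NaHCO3 (CH2Cl2, 0 °C) then epoxidises only the electron-rich C3=C4 bond, from the α face, to the 3α,4α-epoxide F2. Cp2TiCl (trivalent titanium, made from Cp2TiCl2 and Mn dust) with 1,4-cyclohexadiene in THF opens the epoxide homolytically to the tertiary C4 radical, which takes hydrogen from the α face. This gives the anti-Markovnikov 3α-alcohol with the 4β-methyl group, and the route is rejoined at 12.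

Step 9, acid isomerisation of the epoxy ketone to the diosphenol (possible ring contraction or incomplete dehydration). The fallback sets out from 12 and oxidises C9 through a regiodefined enolate instead. Li in NH3(l)/THF at −78 °C reduces the enone, and the C8–C9 enolate (with the C3 alkoxide) is trapped with Me3SiCl/Et3N to give the trans-fused bis(trimethylsilyl) enol ether F3. Rubottom oxidation (mCPBA, NaHCO3, CH2Cl2, then dilute HCl) gives the 3α,9α-dihydroxy-8-ketone F4. Cu(OAc)2 (cat.) in MeOH under air oxidises only the acyloin to the 8,9-dione, which enolises to the diosphenol, and the route is rejoined at 14.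

Step 20, esterification of the hindered C3 alcohol with the sensitive acyloxy Z-acid (slow coupling, Z/E scrambling through a vinylketene). The fallback sets out from 26 and 21 and builds the side chain on the core in two stages. Me3SiOTf/2,6-lutidine (CH2Cl2, 0 °C) cleaves the tert-butyl ester of 26 to the trimethylsilyl ester F5, which is not isolated and gives the silyl-protected Z acid F6 on aqueous work-up. EDC·HCl/DMAP (CH2Cl2) couples F6 with 21 to the silyloxy ester F7. HF·pyridine at 0 °C removes the primary TBS group to give the hydroxy ester F8, which is acylated at once with the angelic mixed anhydride 29 (toluene, 60 °C), and the route is rejoined at 33.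

Further compounds
F1 | step 6 | 4,5β-dimethyl-3,9(10)-dien-8-one (9 without the dithiolane) | C[C@]12CCC(=O)C=C1CCC=C2C
F2 | step 6 | 3α,4α-epoxy-4β,5β-dimethyl-9(10)-en-8-one | O1[C@@H]2CCC3=CC(=O)CC[C@]3(C)[C@]12C
F3 | step 9 | 3α,8-bis(trimethylsilyloxy)-4β,5β-dimethyl-10α-H-8(9)-ene (trans-fused silyl enol ether) | C[Si](C)(C)O[C@@H]1CC[C@H]2C=C(O[Si](C)(C)C)CC[C@]2(C)[C@H]1C
F4 | step 9 | 3α,9α-dihydroxy-4β,5β-dimethyl-10α-H-decalin-8-one | O[C@@H]1CC[C@H]2[C@H](O)C(=O)CC[C@]2(C)[C@H]1C
F5 | step 20 | trimethylsilyl (2Z)-4-(tert-butyldimethylsilyloxy)-3-methylbut-2-enoate (not isolated) | C[Si](C)(C)OC(=O)/C=C(C)\CO[Si](C)(C)C(C)(C)C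
F6 | step 20 | (2Z)-4-(tert-butyldimethylsilyloxy)-3-methylbut-2-enoic acid | OC(=O)/C=C(C)\CO[Si](C)(C)C(C)(C)C
F7 | step 20 | C3 ester of 21 with F6 | CC(C)(C)[Si](C)(C)OC/C(C)=C\C(=O)O[C@@H]1CCC2=C(OCOC)C(=O)C(=C(C)C)C[C@]2(C)[C@H]1C
F8 | step 20 | C3 (2Z)-4-hydroxy-3-methylbut-2-enoate of 21 | OC/C(C)=C\C(=O)O[C@@H]1CCC2=C(OCOC)C(=O)C(=C(C)C)C[C@]2(C)[C@H]1C
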